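**Plan**
1. Ring locants used below: C-1 is the ring carbon on the bridging methine, C-2 the C–OH carbon, C-3 a CMe2, C-4 the C=O between the two CMe2 carbons, C-5 the other CMe2, C-6 the remaining C=O.
2. Retrosynthesis: cut C-4–C-5 in both rings at once (double retro-Dieckmann) to an acyclic bis(3,5-dioxo ester); cut both C-1–C-2 bonds (retro C-acylation) to a symmetric 1,5-diketone and two dimethylmalonyl half-ester chlorides; cut both isopropyl–carbonyl bonds to 3-isobutylglutaric acid.
3. Forward, two-directional: the diacid already holds the bridging methine, its isobutyl group and both C-1 carbons in symmetric form. Both ends are elaborated identically (bis-Weinreb amide, bis-isopropyl ketone, bis-C-acylation) and both rings are closed last, in one operation.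
4. Enabling feature: each ring is a 2,2,4,4-tetramethylcyclohexane-1,3,5-trione. Quaternary C-3 cannot enolise, so the C-5 methine is the only carbon nucleophile able to reach the C-4 ester. The acidic C-1/C-2 enol of each ring is deprotonated irreversibly, which drives closure onto the hindered ester, and the two rings are identical, so one set of conditions closes both.
5. Stereochemistry: the target has no stereocentre (two identical rings on the methine); the stereocentres that arise in two intermediates are erased.

Key step: step 5

Remark: the target is taken as the drawn enol tautomer of an achiral bis(β-triketone); 3-isobutylglutaric acid and dimethylmalonic acid monomethyl ester are taken as commercial.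

**Step 1**
Reactants: 1 3-(2-methylpropyl)pentanedioic acid (3-isobutylglutaric acid)
Product: 2 N1,N5-dimethoxy-N1,N5-dimethyl-3-(2-methylpropyl)pentanediamide
Conditions: MeNH(OMe)·HCl (3 equiv), EDC·HCl (3 equiv), HOBt (0.2 equiv), N-methylmorpholine (7 equiv), CH2Cl2, 0 °C to rt
Reagents that add atoms: N,O-dimethylhydroxylamine hydrochloride (CNOC.Cl)
Why: Carbodiimide/HOBt amide coupling of both carboxyl groups; the amine is secondary, so no imide can form, and excess reagent should carry both arms to the Weinreb amide.

**Step 2**
Reactants: 2 N1,N5-dimethoxy-N1,N5-dimethyl-3-(2-methylpropyl)pentanediamide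
Product: 4 2,8-dimethyl-5-(2-methylpropyl)nonane-3,7-dione, via bis-magnesium hemiaminal chelate 3 (not isolated)
Conditions: i-PrMgCl (3.5 equiv), THF, 0 °C to rt; then 1 M HCl, 0 °C
Reagents that add atoms: isopropylmagnesium chloride (CC(C)[Mg]Cl)
Why: Weinreb ketone synthesis: the N-methoxy magnesium chelate 3 holds each carbonyl at the tetrahedral stage, so only one isopropyl group should add per arm and the ketones appear only on acidic work-up.

**Step 3**
Reactants: 5 3-methoxy-2,2-dimethyl-3-oxopropanoic acid
Product: 6 methyl 3-chloro-2,2-dimethyl-3-oxopropanoate
Conditions: (COCl)2 (1.3 equiv), DMF (cat.), CH2Cl2, 0 °C to rt; evaporate, use crude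
Reagents that add atoms: oxalyl chloride (O=C(Cl)C(Cl)=O)
Why: Standard acid chloride formation with oxalyl chloride under Vilsmeier-type catalysis; the quaternary α-carbon excludes ketene formation and the methyl ester is untouched.

**Step 4**
Reactants: 4 2,8-dimethyl-5-(2-methylpropyl)nonane-3,7-dione; 6 methyl 3-chloro-2,2-dimethyl-3-oxopropanoate
Product: 8 dimethyl 2,2,8,8-tetramethyl-4,6-bis(2-methylpropanoyl)-5-(2-methylpropyl)-3,7-dioxononanedioate, via bis-bromomagnesium enolate 7 (not isolated)
Conditions: 6 (2.5 equiv), MgBr2·OEt2 (5 equiv), i-Pr2NEt (6 equiv), CH2Cl2, 0 °C to rt; then 1 M HCl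
Reagents that add atoms: none
Why: Magnesium-promoted soft enolisation and C-acylation (crossed Claisen-type synthesis of 1,3-diketones): MgBr2 coordination lets the hindered amine deprotonate each ketone at the less substituted CH2 to give 7, which should be acylated on carbon by the ketene-incapable acid chloride, while the only aldol-competent carbons of the 1,5-diketone are its hindered isopropyl methines, so self-cyclisation of 4 should not compete.

**Step 5**
Reactants: 8 dimethyl 2,2,8,8-tetramethyl-4,6-bis(2-methylpropanoyl)-5-(2-methylpropyl)-3,7-dioxononanedioate
Product: 11 Watsonianone A, via dipotassium bis-diketonate 9 (not isolated), via dipotassium bis-enolate 10 (not isolated)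
Conditions: KOtBu (5 equiv), THF, 0 °C to 50 °C; then 1 M HCl
Reagents that add atoms: none
Why: KOtBu first turns both 1,3-diketone units of 8 into the diketonates 9; reversible removal of the isopropyl methine hydrogen (future C-5) on each arm then gives the terminal carbanion of a 1,3-diketone dianion, which adds to the methyl ester carbon (future C-4) and expels methoxide, and each cyclic triketone formed is held as its vinylogous carboxylate in 10 until acidification. The closest known reaction type is the Dieckmann (intramolecular Claisen) cyclisation of 3,5-dioxoalkanoates to cyclohexane-1,3,5-triones, together with the ester acylation of 1,3-diketone dianions at their terminal carbon, here run on both arms of one molecule at once. Each of the two rings closes in the 6-(enolendo)-exo-trig mode. No stereocentre is created: the two CH stereocentres of 8 become sp2 carbons (C-1 of each ring), so all diastereomers and tautomers of 8 should converge on one achiral product. The step needs attack through carbon and not oxygen, attack on the ester of the same arm and not of the other arm, and closure faster than retro-Claisen or retro-Michael cleavage; quaternary C-3 leaves the isopropyl methine as the only carbon nucleophile, the same-arm ester gives a six-membered ring (helped by the gem-dimethyl groups) against an eight-membered one, and the diketonate form shields the ketones from alkoxide. Because the steps before the final deprotonation are reversible and only the carbon-cyclised product ends as a stabilised enolate, any oxygen-cyclised enol lactone should be reopened by methoxide and returned to the productive path.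

**Compound list**
1 | 3-(2-methylpropyl)pentanedioic acid (3-isobutylglutaric acid) | CC(C)CC(CC(=O)O)CC(=O)O | starting material
2 | N1,N5-dimethoxy-N1,N5-dimethyl-3-(2-methylpropyl)pentanediamide | CC(C)CC(CC(=O)N(C)OC)CC(=O)N(C)OC | intermediate
3 | bis(chloromagnesium) 2,8-dimethyl-3,7-bis[methoxy(methyl)amino]-5-(2-methylpropyl)nonane-3,7-diolate (diastereomer mixture, configuration without consequence) | CC(C)CC(CC(O[Mg]Cl)(C(C)C)N(C)OC)CC(O[Mg]Cl)(C(C)C)N(C)OC | intermediate (not isolated)
4 | 2,8-dimethyl-5-(2-methylpropyl)nonane-3,7-dione | CC(C)CC(CC(=O)C(C)C)CC(=O)C(C)C | intermediate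
5 | 3-methoxy-2,2-dimethyl-3-oxopropanoic acid | COC(=O)C(C)(C)C(=O)O | starting material
6 | methyl 3-chloro-2,2-dimethyl-3-oxopropanoate | COC(=O)C(C)(C)C(Cl)=O | intermediate
7 | bis(bromomagnesium) 2,8-dimethyl-5-(2-methylpropyl)nona-3,6-diene-3,7-diolate (enolate geometry not defined, without consequence) | CC(C)CC(C=C(O[Mg]Br)C(C)C)C=C(O[Mg]Br)C(C)C | intermediate (not isolated)
8 | dimethyl 2,2,8,8-tetramethyl-4,6-bis(2-methylpropanoyl)-5-(2-methylpropyl)-3,7-dioxononanedioate (mixture of diastereomers and keto–enol tautomers, all used) | COC(=O)C(C)(C)C(=O)C(C(=O)C(C)C)C(CC(C)C)C(C(=O)C(C)C)C(=O)C(C)(C)C(=O)OC | intermediate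
9 | dipotassium bis(1,3-diketonate) of 8 (deprotonated at the two CH carbons between the ketones) | CC(C)CC(C(C(=O)C(C)(C)C(=O)OC)=C([O-])C(C)C)C(C(=O)C(C)(C)C(=O)OC)=C([O-])C(C)C.[K+].[K+] | intermediate (not isolated)
10 | dipotassium bis-enolate of Watsonianone A | CC(C)CC(C1=C([O-])C(C)(C)C(=O)C(C)(C)C1=O)C1=C([O-])C(C)(C)C(=O)C(C)(C)C1=O.[K+].[K+] | intermediate (not isolated)
11 | Watsonianone A, 2,2'-(3-methylbutane-1,1-diyl)bis(3-hydroxy-4,4,6,6-tetramethylcyclohex-2-ene-1,5-dione) | CC(C)CC(C1=C(O)C(C)(C)C(=O)C(C)(C)C1=O)C1=C(O)C(C)(C)C(=O)C(C)(C)C1=O | target

**Totals**
Total step count: 5. Longest linear sequence: 4 steps (steps 1, 2, 4, 5); step 3 is a one-step side branch that prepares 6.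

**Steps most likely to fail**

Step 5. The substrate may fragment instead of closing: retro-Michael loss of one diketone arm while only one arm is deprotonated, retro-Claisen cleavage by the methoxide released, or a stalled second closure because deprotonation of the hindered isopropyl methine next to a diketonate is slow. The fallback builds one ring at a time and joins the rings at the methine afterwards; it sets out from 6 and comes back at 11. Commercial 3-methylbutan-2-one would be C-acylated at its methyl group with 6 (MgBr2·OEt2, i-Pr2NEt, CH2Cl2) to give methyl 2,2,6-trimethyl-3,5-dioxoheptanoate F1. A single Dieckmann closure of F1 (KOtBu, THF; then HCl) should give 2,2,4,4-tetramethylcyclohexane-1,3,5-trione F2 (syncarpic acid). Two equivalents of F2 and commercial 3-methylbutanal would then be combined under amine catalysis (piperidine cat., CH2Cl2, rt): Knoevenagel condensation gives 2,2,4,4-tetramethyl-6-(3-methylbutylidene)cyclohexane-1,3,5-trione F3 (not isolated), and Michael addition of the second F2 to it should give 11.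

Step 4. Acylation may go through the enolate oxygen, stall after one arm, or be diverted by attack of the second arm's enolate on the ester of the first arm; the α-quaternary acid chloride makes all three more likely. The fallback reverses the order in which the two acyl groups are attached to C-1; it sets out from 2 and comes back at 8. The lithium enolate of methyl 2-methylpropanoate (LiN(i-Pr)2, THF, −78 °C) would be added to both Weinreb amide groups of 2 to give dimethyl 2,2,8,8-tetramethyl-5-(2-methylpropyl)-3,7-dioxononanedioate F4, whose ketones can enolise only toward the chain CH2 groups. C-acylation of F4 with the small 2-methylpropanoyl chloride (MgBr2·OEt2, i-Pr2NEt, CH2Cl2) should then give 8.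

Step 2. The basic secondary Grignard reagent may deprotonate α to the amide or transfer a β-hydride instead of adding, so that one arm returns as amide or is reduced. The fallback replaces carbonyl addition by an acyl cross-coupling; it sets out from 1 and comes back at 4. The diacid 1 would be converted with oxalyl chloride (cat. DMF, CH2Cl2) into 3-(2-methylpropyl)pentanedioyl dichloride F5. F5 would then be coupled with i-PrMgCl under Fe(acac)3 catalysis (THF, −78 °C), where acyl transfer should outrun addition to the ketone formed, to give 4.

**Further compounds**
F1 | step 5 | methyl 2,2,6-trimethyl-3,5-dioxoheptanoate | COC(=O)C(C)(C)C(=O)CC(=O)C(C)C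
F2 | step 5 | 2,2,4,4-tetramethylcyclohexane-1,3,5-trione (syncarpic acid) | CC1(C)C(=O)CC(=O)C(C)(C)C1=O
F3 | step 5 | 2,2,4,4-tetramethyl-6-(3-methylbutylidene)cyclohexane-1,3,5-trione | CC(C)CC=C1C(=O)C(C)(C)C(=O)C(C)(C)C1=O
F4 | step 4 | dimethyl 2,2,8,8-tetramethyl-5-(2-methylpropyl)-3,7-dioxononanedioate | COC(=O)C(C)(C)C(=O)CC(CC(C)C)CC(=O)C(C)(C)C(=O)OC
F5 | step 2 | 3-(2-methylpropyl)pentanedioyl dichloride | CC(C)CC(CC(Cl)=O)CC(Cl)=O
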